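**Plan**

- Retrosynthesis: the chroman bond C4–C4a is cut together with a retro-1,2-shift of ring B from C3 back to C4. This unravels the isoflavan into a linear (R)-1-aryl-3-aryloxypropan-2-ol, which is cut at ArB–CH2 (aryllithium + glycidyl aryl ether) and at ArA–O–CH2 (phenol + glycidol); ring B is cut at C3'–prenyl and at the pyran ring (resorcinol + prenal).
- Forward order: the dimethylpyran on ring B is made first, then the prenyl group and the three-carbon linker are attached by two successive directed ortho-metalations, and the chroman ring C closes last, in the cascade.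
- Stereochemistry: the only stereocentre comes from (S)-glycidol. Its carbinol carbon is inverted once, stereospecifically, when ring B migrates onto it, which should turn the (R)-carbinol into the (R)-isoflavan.
- Enabling feature: C3 lies between two CH2 groups (C2–O1 and C4–C4a). Ring B is bound through C1', which is para to the pyran oxygen O-4' and ortho to O-2', so it is a strong neighbouring and migrating group. C4a of ring A is para to the 7-oxygen and ortho to O1, so it is an internal Friedel–Crafts nucleophile placed for six-membered closure.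
- Both phenols travel as MOM ethers, which also direct both lithiations, and are released in one final step.

Key step: step 7

Remark: atom labels follow isoflavan usage (rings A/C = chroman with O1, C2, C3, C4, C4a–C8a; ring B = aryl group on C3, C1'–C6'). For ring-B building blocks chromene locants are used: chromene C6 = C1', C7 = C2', C8 = C3'. The target stereocentre (C3) is (R).

**Step 1**
Reactants: 1 resorcinol; 2 3-methylbut-2-enal
Product: 3 2,2-dimethyl-2H-chromen-7-ol
Conditions: pyridine, 140 °C (sealed tube), 1 in excess
Reagents that add atoms: none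
Why: Condensation of the enal at C4 of resorcinol (ortho to one OH, para to the other), dehydration to an ortho-quinone methide and oxa-6π electrocyclisation (formal [3+3] chromene annulation) should give the 7-hydroxychromene, with excess resorcinol limiting a second annulation.

**Step 2**
Reactants: 3 2,2-dimethyl-2H-chromen-7-ol
Product: 4 7-(methoxymethoxy)-2,2-dimethyl-2H-chromene
Conditions: NaH, DMF, 0 °C; MOMCl, 0 °C → rt
Reagents that add atoms: chloromethyl methyl ether (MOMCl), COCCl
Why: O-Alkylation of the sodium phenoxide (Williamson-type) installs the MOM acetal, which serves as protecting group and as ortho-directing group for steps 3 and 6.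

**Step 3**
Reactants: 4 7-(methoxymethoxy)-2,2-dimethyl-2H-chromene; 5 1-bromo-3-methylbut-2-ene
Product: 7 7-(methoxymethoxy)-2,2-dimethyl-8-(3-methylbut-2-en-1-yl)-2H-chromene, via C8 aryllithium 6 (not isolated)
Conditions: n-BuLi, THF, 0 °C → rt; CuBr·SMe2 (10 mol %), 5, −78 °C → rt
Reagents that add atoms: none
Why: Directed ortho-metalation should occur at C8, the position flanked by the MOM ether and the pyran oxygen (cooperative direction as in 1,3-dialkoxybenzenes), and copper-catalysed SN2 allylation with prenyl bromide then installs the 3'-prenyl group.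

**Step 4**
Reactants: 1 resorcinol
Product: 8 3-(methoxymethoxy)phenol
Conditions: NaH (1 equiv), THF/DMF, 0 °C; MOMCl (1 equiv); 1 in excess (3 equiv)
Reagents that add atoms: chloromethyl methyl ether (MOMCl), COCCl
Why: Mono-O-alkylation of the monosodium salt of excess resorcinol (statistical desymmetrisation of a symmetric diphenol) should give the mono-MOM ether, separable from recovered resorcinol and the bis-ether.

**Step 5**
Reactants: 8 3-(methoxymethoxy)phenol; 9 (S)-glycidol
Product: 10 (R)-2-{[3-(methoxymethoxy)phenoxy]methyl}oxirane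
Conditions: PPh3, DIAD, THF, 0 °C → rt
Reagents that add atoms: none
Why: The Mitsunobu etherification takes place at the primary carbinol carbon, so the epoxide stereocentre is not touched; (S)-glycidol gives the (R)-glycidyl aryl ether only because CH2OAr outranks the ring CH2 in the CIP order.

**Step 6**
Reactants: 7 7-(methoxymethoxy)-2,2-dimethyl-8-(3-methylbut-2-en-1-yl)-2H-chromene; 10 (R)-2-{[3-(methoxymethoxy)phenoxy]methyl}oxirane
Product: 12 (R)-1-[7-(methoxymethoxy)-2,2-dimethyl-8-(3-methylbut-2-en-1-yl)-2H-chromen-6-yl]-3-[3-(methoxymethoxy)phenoxy]propan-2-ol, via C6 aryllithium 11 (not isolated)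
Conditions: n-BuLi, THF, 0 °C → rt; −78 °C, 10 then BF3·OEt2; H2O
Reagents that add atoms: none
Why: The MOM group directs lithiation to C6, the only free position ortho to it (ring lithiation of prenyl-bearing MOM ethers has precedent), and the BF3-promoted SN2 opening of the terminal epoxide by the aryllithium occurs at the unsubstituted CH2, so the carbinol centre keeps the configuration of 10 and is (R) (directed ortho-metalation, Lewis-acid-promoted organolithium epoxide opening).

**Step 7**
Reactants: 12 (R)-1-[7-(methoxymethoxy)-2,2-dimethyl-8-(3-methylbut-2-en-1-yl)-2H-chromen-6-yl]-3-[3-(methoxymethoxy)phenoxy]propan-2-ol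
Product: 15 7-(methoxymethoxy)-6-[(3R)-7-(methoxymethoxy)-3,4-dihydro-2H-chromen-3-yl]-2,2-dimethyl-8-(3-methylbut-2-en-1-yl)-2H-chromene, via secondary triflate 13 (not isolated), via phenonium triflate 14 (not isolated)
Conditions: Tf2O (1.2 equiv), 2,6-di-tert-butyl-4-methylpyridine (2.5 equiv), CH2Cl2 (0.01 M), −78 → −20 °C
Reagents that add atoms: none
Why: Proposed new method: O-triflation of the carbinol makes a leaving group that is expelled with anchimeric assistance (Ar1-3 participation) by ring B, whose ipso carbon C1' is para to the pyran oxygen and ortho to the 2'-OMOM group, giving the spirocyclopropyl cyclohexadienyl (phenonium) ion 14, and C4a of ring A then opens the cyclopropane at its CH2 carbon in an intramolecular Friedel–Crafts alkylation, so that ring B ends on C3 and the former ArCH2 carbon becomes C4. The closest known reaction types are the stereospecific 1,2-aryl shifts of β-arylalkyl sulfonates and of flavan-3-ol sulfonates through phenonium ions, the Friedel–Crafts capture of phenonium ions by arenes, and the 6-endo epoxide–arene cyclisation of aryl glycidyl ethers to chroman-3-ols, of which 14 is the all-carbon counterpart. Ring C is closed by C4–C4a bond formation in a 6-endo opening of the three-membered ring; the competing 5-exo attack at C3 would need a backside Friedel–Crafts closure of a dihydrobenzofuran through a two-atom tether, which is geometrically strained, and C3 is further deactivated by its β-aryloxy group. The single stereocentre C3 is controlled by the substrate: aryl participation is anti to the leaving group, the carbinol carbon from (S)-glycidol is inverted exactly once and is not touched when the cyclopropane opens at C4, so (R)-12 should give (R)-15. The step needs aryl participation rather than O-5 participation of the 2'-acetal oxygen (expected because the ipso carbon of a 2,4-dioxygenated arene is far more nucleophilic than a hindered, electron-poor acetal oxygen) and attack para rather than ortho to the 7-OMOM group on ring A (the ortho site lies between two oxygens and is hindered). The hindered pyridine base takes up both equivalents of TfOH, so the chromene, the prenyl group and the MOM acetals should not meet free acid.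

**Step 8**
Reactants: 15 7-(methoxymethoxy)-6-[(3R)-7-(methoxymethoxy)-3,4-dihydro-2H-chromen-3-yl]-2,2-dimethyl-8-(3-methylbut-2-en-1-yl)-2H-chromene
Product: 17 6-[(3R)-7-hydroxy-3,4-dihydro-2H-chromen-3-yl]-2,2-dimethyl-8-(3-methylbut-2-en-1-yl)-2H-chromen-7-ol (target), via bis(trimethylsilyl) ether 16 (not isolated)
Conditions: TMSOTf, 2,2'-bipyridyl, CH2Cl2, 0 °C → rt; then H2O, rt
Reagents that add atoms: none
Why: The silyl triflate/2,2'-bipyridyl reagent converts aryl MOM ethers into aryl TMS ethers under buffered, non-protic conditions that should spare the chromene and prenyl olefins, and aqueous hydrolysis then releases both phenols without affecting the non-epimerisable C3 (mild aryl MOM ether cleavage).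

**Compound list**

1 | resorcinol | Oc1cccc(O)c1 | starting material
2 | 3-methylbut-2-enal | CC(C)=CC=O | starting material
3 | 2,2-dimethyl-2H-chromen-7-ol | CC1(C)C=Cc2ccc(O)cc2O1 | intermediate
4 | 7-(methoxymethoxy)-2,2-dimethyl-2H-chromene | COCOc1ccc2C=CC(C)(C)Oc2c1 | intermediate
5 | 1-bromo-3-methylbut-2-ene (prenyl bromide) | CC(C)=CCBr | starting material
6 | [7-(methoxymethoxy)-2,2-dimethyl-2H-chromen-8-yl]lithium | COCOc1ccc2C=CC(C)(C)Oc2c1[Li] | intermediate
7 | 7-(methoxymethoxy)-2,2-dimethyl-8-(3-methylbut-2-en-1-yl)-2H-chromene | COCOc1ccc2C=CC(C)(C)Oc2c1CC=C(C)C | intermediate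
8 | 3-(methoxymethoxy)phenol | COCOc1cccc(O)c1 | intermediate
9 | (S)-glycidol [(S)-oxiran-2-ylmethanol] | OC[C@H]1CO1 | starting material
10 | (R)-2-{[3-(methoxymethoxy)phenoxy]methyl}oxirane | COCOc1cccc(OC[C@H]2CO2)c1 | intermediate
11 | [7-(methoxymethoxy)-2,2-dimethyl-8-(3-methylbut-2-en-1-yl)-2H-chromen-6-yl]lithium | COCOc1c([Li])cc2C=CC(C)(C)Oc2c1CC=C(C)C | intermediate
12 | (R)-1-[7-(methoxymethoxy)-2,2-dimethyl-8-(3-methylbut-2-en-1-yl)-2H-chromen-6-yl]-3-[3-(methoxymethoxy)phenoxy]propan-2-ol | COCOc1c(C[C@@H](O)COc2cccc(OCOC)c2)cc2C=CC(C)(C)Oc2c1CC=C(C)C | intermediate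
13 | (R)-1-[7-(methoxymethoxy)-2,2-dimethyl-8-(3-methylbut-2-en-1-yl)-2H-chromen-6-yl]-3-[3-(methoxymethoxy)phenoxy]propan-2-yl trifluoromethanesulfonate | COCOc1c(C[C@@H](OS(=O)(=O)C(F)(F)F)COc2cccc(OCOC)c2)cc2C=CC(C)(C)Oc2c1CC=C(C)C | intermediate
14 | phenonium ion: spiro[cyclopropane-1,6'-chromenylium] cation carrying the CH2O-aryl group on the cyclopropane (R at that carbon), as triflate ion pair | [O+]1=C2C(CC=C(C)C)=C(OCOC)C3(C[C@H]3COc4cccc(OCOC)c4)C=C2C=CC1(C)C.[O-]S(=O)(=O)C(F)(F)F | intermediate
15 | 7-(methoxymethoxy)-6-[(3R)-7-(methoxymethoxy)-3,4-dihydro-2H-chromen-3-yl]-2,2-dimethyl-8-(3-methylbut-2-en-1-yl)-2H-chromene | CC(C)=CCc1c(OCOC)c([C@@H]2COc3cc(OCOC)ccc3C2)cc2c1OC(C)(C)C=C2 | intermediate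
16 | bis(trimethylsilyl) ether of the target | CC(C)=CCc1c(O[Si](C)(C)C)c([C@@H]2COc3cc(O[Si](C)(C)C)ccc3C2)cc2c1OC(C)(C)C=C2 | intermediate
17 | 6-[(3R)-7-hydroxy-3,4-dihydro-2H-chromen-3-yl]-2,2-dimethyl-8-(3-methylbut-2-en-1-yl)-2H-chromen-7-ol | CC(C)=CCc1c(O)c([C@@H]2COc3cc(O)ccc3C2)cc2c1OC(C)(C)C=C2 | target

**Totals**

Total step count: 8. Longest linear sequence: 6 (steps 1, 2, 3, 6, 7, 8).

**Steps most likely to fail**

1. Step 7 (proposed new method). Ionisation of the triflate may not be channelled cleanly through aryl participation. Possible diversions are attack of the 2'-acetal oxygen on C3 (loss of the MOM group and closure of a dihydrobenzofuran), elimination, or a hydride shift in the bridged ion before ring A closes. Any unassisted ionisation would also erode the stereochemical fidelity. Fallback with known chemistry, setting out from 7 and coming back at 15: lithiation of 7 as in step 6 and quenching with 1,2-dibromotetrachloroethane should give 6-bromo-7-(methoxymethoxy)-2,2-dimethyl-8-(3-methylbut-2-en-1-yl)-2H-chromene F1. Commercial 7-hydroxychroman-4-one is converted (NaH, MOMCl) into 7-(methoxymethoxy)chroman-4-one F2. Pd-catalysed ketone α-arylation of F2 with F1 (Pd2(dba)3, bulky biarylphosphine, NaOtBu, toluene) should give the racemic isoflavanone 7-(methoxymethoxy)-3-[7-(methoxymethoxy)-2,2-dimethyl-8-(3-methylbut-2-en-1-yl)-2H-chromen-6-yl]chroman-4-one F3. Noyori–Ikariya transfer hydrogenation under dynamic kinetic resolution (RuCl[(R,R)-TsDPEN](p-cymene), HCO2H/Et3N) should funnel both enantiomers of the readily enolised F3 into the cis alcohol (3R,4R)-7-(methoxymethoxy)-3-[7-(methoxymethoxy)-2,2-dimethyl-8-(3-methylbut-2-en-1-yl)-2H-chromen-6-yl]chroman-4-ol F4. Ionic deoxygenation of the doubly activated benzylic alcohol (Et3SiH, BF3·OEt2, CH2Cl2, −78 °C) then returns to 15.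

2. Step 6. The BF3-activated glycidyl ether may be consumed by intramolecular Friedel–Crafts cyclisation or by halide/fluoride opening faster than it is attacked by the hindered aryllithium. Part of the base may also deprotonate the benzylic/allylic CH2 of the prenyl group. Fallback, setting out from 7 and coming back at 12: the aryllithium from 7 is transmetallated (MgBr2·OEt2) and reacted under CuI catalysis, without Lewis acid, with commercial (R)-epichlorohydrin to give (R)-1-chloro-3-[7-(methoxymethoxy)-2,2-dimethyl-8-(3-methylbut-2-en-1-yl)-2H-chromen-6-yl]propan-2-ol F5. NaOH closes this to (R)-7-(methoxymethoxy)-2,2-dimethyl-8-(3-methylbut-2-en-1-yl)-6-(oxiran-2-ylmethyl)-2H-chromene F6. Opening of F6 at its terminal carbon by phenol 8 (K2CO3 or CsF, DMF, 80 °C) forms the aryl ether bond last and gives 12 with the same (R) carbinol centre.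

3. Step 1. Annulation at C2 of resorcinol (giving the 5-hydroxy isomer) and a second annulation on the product may lower the throughput of the first intermediate. Fallback, setting out from 1 and coming back at 3: acylation/oxa-Michael cyclisation of 1 with 3-methylbut-2-enoic acid (MsOH/P2O5, 70 °C) should give 7-hydroxy-2,2-dimethylchroman-4-one F7 regioselectively. Reduction with LiAlH4 (THF, reflux) should give 2,2-dimethylchroman-4,7-diol F8, and acid-catalysed dehydration of this para-hydroxybenzylic alcohol (cat. p-TsOH, toluene, 60 °C) gives 3.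

**Further compounds**

F1 | step 7 | 6-bromo-7-(methoxymethoxy)-2,2-dimethyl-8-(3-methylbut-2-en-1-yl)-2H-chromene | COCOc1c(Br)cc2C=CC(C)(C)Oc2c1CC=C(C)C
F2 | step 7 | 7-(methoxymethoxy)chroman-4-one | COCOc1ccc2C(=O)CCOc2c1
F3 | step 7 | rac-7-(methoxymethoxy)-3-[7-(methoxymethoxy)-2,2-dimethyl-8-(3-methylbut-2-en-1-yl)-2H-chromen-6-yl]chroman-4-one | COCOc1ccc2C(=O)C(COc2c1)c1cc2C=CC(C)(C)Oc2c(CC=C(C)C)c1OCOC
F4 | step 7 | (3R,4R)-7-(methoxymethoxy)-3-[7-(methoxymethoxy)-2,2-dimethyl-8-(3-methylbut-2-en-1-yl)-2H-chromen-6-yl]chroman-4-ol | COCOc1c(cc2C=CC(C)(C)Oc2c1CC=C(C)C)[C@@H]1COc2cc(OCOC)ccc2[C@@H]1O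
F5 | step 6 | (R)-1-chloro-3-[7-(methoxymethoxy)-2,2-dimethyl-8-(3-methylbut-2-en-1-yl)-2H-chromen-6-yl]propan-2-ol | COCOc1c(C[C@@H](O)CCl)cc2C=CC(C)(C)Oc2c1CC=C(C)C
F6 | step 6 | (R)-7-(methoxymethoxy)-2,2-dimethyl-8-(3-methylbut-2-en-1-yl)-6-(oxiran-2-ylmethyl)-2H-chromene | COCOc1c(C[C@@H]2CO2)cc2C=CC(C)(C)Oc2c1CC=C(C)C
F7 | step 1 | 7-hydroxy-2,2-dimethylchroman-4-one | CC1(C)CC(=O)c2ccc(O)cc2O1
F8 | step 1 | 2,2-dimethylchroman-4,7-diol | CC1(C)CC(O)c2ccc(O)cc2O1
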